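Ring C of the lower gallocatechin unit is treated as a formal hetero-Diels–Alder adduct: its O1–C2 fragment is the carbonyl group of a 3,4,5-trioxygenated benzaldehyde, spliced between C8a of ring A and C3. The key step adds that aldehyde to an aryl enoxysilane (C8a–F, C4a–C4(OSiMe3)=C3) already carrying the complete, stereodefined upper unit at C8: a catalyst-controlled Mukaiyama aldol addition forms C2–C3, and the released C2 alkoxide displaces the fluoride on C8a, activated by the C4 ketone, to form O1–C8a and close the pyran ring in the same flask. The precursor is an open-chain 2-fluoroaryl α-alkoxy ketone; the C4 carbonyl is deleted afterwards.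

Key step: step 10

Remark: 1-(benzyloxy)-3,5-difluorobenzene, the aryl bromide used in step 5 and the L-fructose-derived enantiomer of the Shi ketone are taken as purchasable; the usual D-fructose-derived ketone gives (R,R)-epoxides from trans-β-substituted styrenes and would give the wrong enantiomer here.
Remark: the (R,R)-bisphosphoramide of step 10 is taken to expose the Re face of aryl aldehydes to enoxysilanes; if the sense is opposite, its (S,S)-enantiomer is used.
Remark: the lower unit carries flavan locants (O1, C2, C3, C4, C4a, C5–C8, C8a); the upper unit is described by its diarylmethine carbon and its carbinol carbon. PMB = 4-methoxybenzyl, Bn = benzyl.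

Step 1
Reactants: 1 1-(benzyloxy)-3,5-difluorobenzene; 2 benzyl alcohol
Product: 3 1,3-bis(benzyloxy)-5-fluorobenzene
Conditions: NaH, 2 (1.05 equiv), N-methylpyrrolidone, 0 to 90 °C
Reagents that add atoms: none
Why: SNAr by sodium benzyloxide on a C–F bond still activated by the meta fluorine; the reaction should stop at the bis-ether because the second alkoxy group makes the last C–F bond less electrophilic.

Step 2
Reactants: 3 1,3-bis(benzyloxy)-5-fluorobenzene; 4 acrolein
Product: 6 1-[2,4-bis(benzyloxy)-6-fluorophenyl]prop-2-en-1-ol (racemic), via aryllithium 5 (not isolated)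
Conditions: n-BuLi, THF, −78 °C; then acrolein, −78 °C
Reagents that add atoms: none
Why: Fluorine-directed ortho-lithiation at the C–H flanked by F and OBn, then 1,2-addition of the aryllithium to the enal below the temperature of LiF loss; the racemic carbinol centre is erased in step 3.

Step 3
Reactants: 6 allylic alcohol; 7 1,3,5-tris(benzyloxy)benzene
Product: 8 (E)-1-[2,4-bis(benzyloxy)-6-fluorophenyl]-3-[2,4,6-tris(benzyloxy)phenyl]prop-1-ene
Conditions: TsOH·H2O (5 mol %), CH2Cl2, 0 °C, excess 7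
Reagents that add atoms: none
Why: Acid-catalysed Friedel–Crafts allylation: the alcohol ionises to an allyl cation stabilised by the 2,4-dialkoxyaryl ring, and the threefold-symmetric arene attacks its unhindered terminus to give the conjugated (E)-alkene.

Step 4
Reactants: 8 (E)-alkene
Product: 9 (2S,3S)-2-[2,4-bis(benzyloxy)-6-fluorophenyl]-3-[2,4,6-tris(benzyloxy)benzyl]oxirane (trans)
Conditions: L-fructose-derived Shi ketone (30 mol %), KHSO5 (as 2KHSO5·KHSO4·K2SO4), K2CO3, Bu4NHSO4, MeCN–CH2(OMe)2–aqueous buffer pH 10.5, 0 °C; used crude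
Reagents that add atoms: potassium peroxymonosulfate, [K+].[O-]S(=O)(=O)OO
Why: Shi asymmetric epoxidation (chiral dioxirane, spiro transition state) of a trans-disubstituted aryl alkene; the L-ketone should give the (S,S)-epoxide, which fixes the upper carbinol centre, and the basic buffer spares the acid-labile epoxide.

Step 5
Reactants: 9 epoxide; 10 5-bromo-1,2,3-tris(benzyloxy)benzene
Product: 12 (1R,2S)-1-[2,4-bis(benzyloxy)-6-fluorophenyl]-1-[3,4,5-tris(benzyloxy)phenyl]-3-[2,4,6-tris(benzyloxy)phenyl]propan-2-ol, via aryllithium 11 (not isolated)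
Conditions: 10, n-BuLi, THF, −78 °C; then 9, BF3·OEt2, −78 °C
Reagents that add atoms: none
Why: BF3-promoted epoxide opening by an organolithium at the benzylic carbon with inversion sets the diarylmethine centre as R; the cation-stabilising 2,4-dialkoxyaryl ring secures the benzylic site, and the Felkin–Anh preference for attack anti to the C–O bond points the same way.

Step 6
Reactants: 12 alcohol
Product: 13 1,5-bis(benzyloxy)-3-fluoro-2-{(1R,2S)-2-[(4-methoxybenzyl)oxy]-1-[3,4,5-tris(benzyloxy)phenyl]-3-[2,4,6-tris(benzyloxy)phenyl]propyl}benzene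
Conditions: NaH, 4-methoxybenzyl chloride, Bu4NI (cat.), DMF, 0 to 23 °C
Reagents that add atoms: 4-methoxybenzyl chloride, COc1ccc(CCl)cc1
Why: Williamson etherification; the PMB ether blocks the upper carbinol oxygen, which would otherwise compete for the aryl fluoride in step 10 by five-membered ring closure.

Step 7
Reactants: 14 2-chloro-N-methoxy-N-methylacetamide; 15 4-methoxybenzyl alcohol
Product: 16 N-methoxy-2-[(4-methoxybenzyl)oxy]-N-methylacetamide
Conditions: NaH, THF, 0 to 23 °C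
Reagents that add atoms: none
Why: Williamson etherification of the α-chloro amide gives the Weinreb amide that carries C3, C4 and the protected C3 oxygen.

Step 8
Reactants: 13 PMB ether; 16 Weinreb amide
Product: 18 1-{4,6-bis(benzyloxy)-2-fluoro-3-[(1R,2S)-2-[(4-methoxybenzyl)oxy]-1-[3,4,5-tris(benzyloxy)phenyl]-3-[2,4,6-tris(benzyloxy)phenyl]propyl]phenyl}-2-[(4-methoxybenzyl)oxy]ethan-1-one, via aryllithium 17 (not isolated)
Conditions: n-BuLi, THF, −78 °C; then 16, −78 to −40 °C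
Reagents that add atoms: none
Why: A second fluorine-directed ortho-lithiation at the only remaining C–H flanked by F and OBn (the future C4a), then Weinreb ketone synthesis, in which the chelated tetrahedral intermediate prevents over-addition.

Step 9
Reactants: 18 ketone
Product: 19 (Z)-trimethylsilyl enol ether of 18 [aryl–C(OSiMe3)=CH–OPMB]
Conditions: Me3SiOTf, Et3N, CH2Cl2, 0 °C; used crude
Reagents that add atoms: trimethylsilyl trifluoromethanesulfonate, C[Si](C)(C)OS(=O)(=O)C(F)(F)F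
Why: Soft enolisation and O-silylation; the (Z)-enoxysilane is expected, but its geometry is not decisive in the open transition state of step 10.

Step 10
Reactants: 19 enoxysilane; 20 3,4,5-tris(benzyloxy)benzaldehyde
Product: 22 (2S,3S)-5,7-bis(benzyloxy)-3-[(4-methoxybenzyl)oxy]-2-[3,4,5-tris(benzyloxy)phenyl]-8-{(1R,2S)-2-[(4-methoxybenzyl)oxy]-1-[3,4,5-tris(benzyloxy)phenyl]-3-[2,4,6-tris(benzyloxy)phenyl]propyl}chroman-4-one (2,3-trans), via trichlorosilyl aldolate 21 (not isolated)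
Conditions: SiCl4, (R,R)-1,1'-binaphthyl-2,2'-diamine-derived dimeric phosphoramide (5 mol %), i-Pr2NEt (10 mol %), CH2Cl2, −78 °C; then CsF, DMF, −78 to 0 °C
Reagents that add atoms: none
Why: The phosphoramide-bound trichlorosilyl cation activates aldehyde 20 and enoxysilane 19 adds through an open transition state to its Re face (Lewis-base-catalysed Mukaiyama aldol addition), forming C2–C3 and setting C2 as S under catalyst control, which overrides the remote centres of the C8 side chain. Fluoride then strips silicon from the aldolate oxygen and the C2 alkoxide attacks C8a, ortho to the C4 carbonyl, expelling fluoride (intramolecular SNAr, a 6-exo addition–elimination) to form O1–C8a and close ring C; the closest known reaction type is the stepwise hetero-Diels–Alder (aldol then cyclisation) reaction of 1-alkoxy-3-siloxydienes with aldehydes, with an arene C–F bond in place of the vinylogous leaving group. C3 ends trans to the C2 aryl group either directly (anti aldol) or by equilibration through the C3 enolate under the basic fluoride conditions, because the 2,3-diequatorial flavanone is the stable isomer. The step needs the C2 oxygen alone to attack C8a: the C3 oxygen and the upper carbinol oxygen are PMB ethers, there is a single C–F bond, and the ortho ketone makes it the only activated site. Retro-aldol cleavage of the free aldolate is the competing process and should be outrun by the six-membered SNAr closure at low temperature.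

Step 11
Reactants: 22 flavanone
Product: 23 (2S,3R)-chroman-4-ol corresponding to 22 (both C4 epimers)
Conditions: NaBH4, THF–MeOH, 0 °C
Reagents that add atoms: none
Why: Borohydride reduction of the flavanone carbonyl; both C4 epimers serve because C4 becomes CH2 in step 12.

Step 12
Reactants: 23 chroman-4-ol
Product: 24 (2S,3R)-5,7-bis(benzyloxy)-2-[3,4,5-tris(benzyloxy)phenyl]-8-{(1R,2S)-2-hydroxy-1-[3,4,5-tris(benzyloxy)phenyl]-3-[2,4,6-tris(benzyloxy)phenyl]propyl}chroman-3-ol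
Conditions: Et3SiH (excess), CF3CO2H (10 vol %), CH2Cl2, 0 °C
Reagents that add atoms: none
Why: Ionic hydrogenation: acid ionises the C4 alcohol to a benzylic cation stabilised by O1 and the 5,7-alkoxy groups, which the silane reduces, and the same medium cleaves both PMB ethers, the silane trapping the 4-methoxybenzyl cation; no stereocentre is touched.

Step 13
Reactants: 24 diol; 25 3,4,5-tris(benzyloxy)benzoic acid
Product: 26 (2S,3R)-5,7-bis(benzyloxy)-8-{(1R,2S)-2-hydroxy-1-[3,4,5-tris(benzyloxy)phenyl]-3-[2,4,6-tris(benzyloxy)phenyl]propyl}-2-[3,4,5-tris(benzyloxy)phenyl]chroman-3-yl 3,4,5-tris(benzyloxy)benzoate (C3 mono-ester, upper carbinol free)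
Conditions: 25 (1.05 equiv), EDC·HCl, DMAP (cat.), CH2Cl2, 0 °C
Reagents that add atoms: none
Why: Steglich esterification with one equivalent of acid; the equatorial C3 hydroxyl of the chroman is far more accessible than the upper carbinol, which is flanked by the diarylmethine carbon and the 2,6-disubstituted benzyl group, so C3 should be acylated first with retention, and any ester formed at the other site converges on 27 in step 14.

Step 14
Reactants: 26 C3 mono-ester; 25 3,4,5-tris(benzyloxy)benzoic acid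
Product: 27 bis[3,4,5-tris(benzyloxy)benzoate] of 24 (heptadeca-O-benzyl target)
Conditions: 25 (excess), EDC·HCl, DMAP (1 equiv), CH2Cl2, 40 °C
Reagents that add atoms: none
Why: Steglich esterification of the hindered upper carbinol under forcing conditions (stoichiometric DMAP, excess activated acid), with retention at the carbinol centre.

Step 15
Reactants: 27 protected target
Product: 28 CNP0155034.3
Conditions: H2 (1 atm), Pd(OH)2 on carbon, THF–MeOH, 23 °C
Reagents that add atoms: none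
Why: Hydrogenolysis of all seventeen benzyl ethers; the gallate esters, the diarylmethine and the flavan C2–O1 bond should survive these conditions.

Compound list
1 | 1-(benzyloxy)-3,5-difluorobenzene | Fc1cc(F)cc(OCc9ccccc9)c1 | starting material
2 | benzyl alcohol | OCc1ccccc1 | starting material
3 | 1,3-bis(benzyloxy)-5-fluorobenzene | Fc1cc(OCc9ccccc9)cc(OCc9ccccc9)c1 | intermediate
4 | acrolein | C=CC=O | starting material
5 | [2,4-bis(benzyloxy)-6-fluorophenyl]lithium (not isolated) | [Li]c1c(F)cc(OCc9ccccc9)cc1OCc9ccccc9 | intermediate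
6 | 1-[2,4-bis(benzyloxy)-6-fluorophenyl]prop-2-en-1-ol (racemic) | OC(C=C)c1c(F)cc(OCc9ccccc9)cc1OCc9ccccc9 | intermediate
7 | 1,3,5-tris(benzyloxy)benzene | c1c(OCc9ccccc9)cc(OCc9ccccc9)cc1OCc9ccccc9 | starting material
8 | (E)-1-[2,4-bis(benzyloxy)-6-fluorophenyl]-3-[2,4,6-tris(benzyloxy)phenyl]prop-1-ene | Fc1cc(OCc9ccccc9)cc(OCc9ccccc9)c1/C=C/Cc4c(OCc9ccccc9)cc(OCc9ccccc9)cc4OCc9ccccc9 | intermediate
9 | (2S,3S)-2-[2,4-bis(benzyloxy)-6-fluorophenyl]-3-[2,4,6-tris(benzyloxy)benzyl]oxirane | Fc1cc(OCc9ccccc9)cc(OCc9ccccc9)c1[C@@H]2O[C@H]2Cc4c(OCc9ccccc9)cc(OCc9ccccc9)cc4OCc9ccccc9 | intermediate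
10 | 5-bromo-1,2,3-tris(benzyloxy)benzene | Brc5cc(OCc9ccccc9)c(OCc9ccccc9)c(OCc9ccccc9)c5 | starting material
11 | [3,4,5-tris(benzyloxy)phenyl]lithium (not isolated) | [Li]c5cc(OCc9ccccc9)c(OCc9ccccc9)c(OCc9ccccc9)c5 | intermediate
12 | (1R,2S)-1-[2,4-bis(benzyloxy)-6-fluorophenyl]-1-[3,4,5-tris(benzyloxy)phenyl]-3-[2,4,6-tris(benzyloxy)phenyl]propan-2-ol | O[C@@H](Cc4c(OCc9ccccc9)cc(OCc9ccccc9)cc4OCc9ccccc9)[C@H](c5cc(OCc9ccccc9)c(OCc9ccccc9)c(OCc9ccccc9)c5)c1c(F)cc(OCc9ccccc9)cc1OCc9ccccc9 | intermediate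
13 | 4-methoxybenzyl ether of 12 | COc8ccc(CO[C@@H](Cc4c(OCc9ccccc9)cc(OCc9ccccc9)cc4OCc9ccccc9)[C@H](c5cc(OCc9ccccc9)c(OCc9ccccc9)c(OCc9ccccc9)c5)c1c(F)cc(OCc9ccccc9)cc1OCc9ccccc9)cc8 | intermediate
14 | 2-chloro-N-methoxy-N-methylacetamide | ClCC(=O)N(C)OC | starting material
15 | 4-methoxybenzyl alcohol | COc1ccc(CO)cc1 | starting material
16 | N-methoxy-2-[(4-methoxybenzyl)oxy]-N-methylacetamide | COc1ccc(COCC(=O)N(C)OC)cc1 | intermediate
17 | aryllithium from 13, Li on the ring carbon between F and OBn (not isolated) | COc8ccc(CO[C@@H](Cc4c(OCc9ccccc9)cc(OCc9ccccc9)cc4OCc9ccccc9)[C@H](c5cc(OCc9ccccc9)c(OCc9ccccc9)c(OCc9ccccc9)c5)c1c(F)c([Li])c(OCc9ccccc9)cc1OCc9ccccc9)cc8 | intermediate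
18 | 1-{4,6-bis(benzyloxy)-2-fluoro-3-[(1R,2S)-2-[(4-methoxybenzyl)oxy]-1-[3,4,5-tris(benzyloxy)phenyl]-3-[2,4,6-tris(benzyloxy)phenyl]propyl]phenyl}-2-[(4-methoxybenzyl)oxy]ethan-1-one | COc8ccc(CO[C@@H](Cc4c(OCc9ccccc9)cc(OCc9ccccc9)cc4OCc9ccccc9)[C@H](c5cc(OCc9ccccc9)c(OCc9ccccc9)c(OCc9ccccc9)c5)c1c(F)c(C(=O)COCc7ccc(OC)cc7)c(OCc9ccccc9)cc1OCc9ccccc9)cc8 | intermediate
19 | (Z)-trimethylsilyl enol ether of 18 | COc8ccc(CO[C@@H](Cc4c(OCc9ccccc9)cc(OCc9ccccc9)cc4OCc9ccccc9)[C@H](c5cc(OCc9ccccc9)c(OCc9ccccc9)c(OCc9ccccc9)c5)c1c(F)c(/C(O[Si](C)(C)C)=C/OCc7ccc(OC)cc7)c(OCc9ccccc9)cc1OCc9ccccc9)cc8 | intermediate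
20 | 3,4,5-tris(benzyloxy)benzaldehyde | O=Cc6cc(OCc9ccccc9)c(OCc9ccccc9)c(OCc9ccccc9)c6 | starting material
21 | (2S,3S)-trichlorosilyl aldolate of 19 and 20, anti (not isolated) | COc8ccc(CO[C@@H](Cc4c(OCc9ccccc9)cc(OCc9ccccc9)cc4OCc9ccccc9)[C@H](c5cc(OCc9ccccc9)c(OCc9ccccc9)c(OCc9ccccc9)c5)c1c(F)c(C(=O)[C@@H](OCc7ccc(OC)cc7)[C@@H](O[Si](Cl)(Cl)Cl)c6cc(OCc9ccccc9)c(OCc9ccccc9)c(OCc9ccccc9)c6)c(OCc9ccccc9)cc1OCc9ccccc9)cc8 | intermediate
22 | (2S,3S)-3-O-PMB flavanone bearing the (1R,2S)-upper unit at C8 | COc8ccc(CO[C@@H](Cc4c(OCc9ccccc9)cc(OCc9ccccc9)cc4OCc9ccccc9)[C@H](c5cc(OCc9ccccc9)c(OCc9ccccc9)c(OCc9ccccc9)c5)c1c(OCc9ccccc9)cc(OCc9ccccc9)c2c1O[C@@H](c6cc(OCc9ccccc9)c(OCc9ccccc9)c(OCc9ccccc9)c6)[C@H](OCc7ccc(OC)cc7)C2=O)cc8 | intermediate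
23 | (2S,3R)-chroman-4-ol from 22, C4 epimers | COc8ccc(CO[C@@H](Cc4c(OCc9ccccc9)cc(OCc9ccccc9)cc4OCc9ccccc9)[C@H](c5cc(OCc9ccccc9)c(OCc9ccccc9)c(OCc9ccccc9)c5)c1c(OCc9ccccc9)cc(OCc9ccccc9)c2c1O[C@@H](c6cc(OCc9ccccc9)c(OCc9ccccc9)c(OCc9ccccc9)c6)[C@H](OCc7ccc(OC)cc7)C2O)cc8 | intermediate
24 | (2S,3R)-5,7-bis(benzyloxy)-2-[3,4,5-tris(benzyloxy)phenyl]-8-{(1R,2S)-2-hydroxy-1-[3,4,5-tris(benzyloxy)phenyl]-3-[2,4,6-tris(benzyloxy)phenyl]propyl}chroman-3-ol | O[C@@H](Cc4c(OCc9ccccc9)cc(OCc9ccccc9)cc4OCc9ccccc9)[C@H](c5cc(OCc9ccccc9)c(OCc9ccccc9)c(OCc9ccccc9)c5)c1c(OCc9ccccc9)cc(OCc9ccccc9)c2c1O[C@@H](c6cc(OCc9ccccc9)c(OCc9ccccc9)c(OCc9ccccc9)c6)[C@H](O)C2 | intermediate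
25 | 3,4,5-tris(benzyloxy)benzoic acid | OC(=O)c1cc(OCc9ccccc9)c(OCc9ccccc9)c(OCc9ccccc9)c1 | starting material
26 | C3 mono[3,4,5-tris(benzyloxy)benzoate] of 24, upper carbinol free | O[C@@H](Cc4c(OCc9ccccc9)cc(OCc9ccccc9)cc4OCc9ccccc9)[C@H](c5cc(OCc9ccccc9)c(OCc9ccccc9)c(OCc9ccccc9)c5)c1c(OCc9ccccc9)cc(OCc9ccccc9)c2c1O[C@@H](c6cc(OCc9ccccc9)c(OCc9ccccc9)c(OCc9ccccc9)c6)[C@H](OC(=O)c7cc(OCc9ccccc9)c(OCc9ccccc9)c(OCc9ccccc9)c7)C2 | intermediate
27 | bis[3,4,5-tris(benzyloxy)benzoate] of 24 | O=C(O[C@@H](Cc4c(OCc9ccccc9)cc(OCc9ccccc9)cc4OCc9ccccc9)[C@H](c5cc(OCc9ccccc9)c(OCc9ccccc9)c(OCc9ccccc9)c5)c1c(OCc9ccccc9)cc(OCc9ccccc9)c2c1O[C@@H](c6cc(OCc9ccccc9)c(OCc9ccccc9)c(OCc9ccccc9)c6)[C@H](OC(=O)c7cc(OCc9ccccc9)c(OCc9ccccc9)c(OCc9ccccc9)c7)C2)c3cc(OCc9ccccc9)c(OCc9ccccc9)c(OCc9ccccc9)c3 | intermediate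
28 | CNP0155034.3 | O=C(O[C@@H](Cc1c(O)cc(O)cc1O)[C@H](c1cc(O)c(O)c(O)c1)c1c(O)cc(O)c2c1O[C@@H](c1cc(O)c(O)c(O)c1)[C@H](OC(=O)c1cc(O)c(O)c(O)c1)C2)c1cc(O)c(O)c(O)c1 | target

Total steps: 15. Longest linear sequence: 14 steps (1 to 6, then 8 to 15); step 7 is a one-step side branch.

Steps most likely to fail

Step 10. The free aldolate may revert to enolate and aldehyde (retro-aldol) faster than it closes the ring, or the hindered, twisted enoxysilane may add with poor facial selectivity, so that the C2-epimeric series builds up. The fallback sets out from 18 and 20 and returns at 22. Ketone 18 is deprotonated with LiN(SiMe3)2 in THF at −78 °C to the lithium enolate F1. Aldehyde 20 is added to give the lithium aldolate F2, and the mixture is warmed to 0 °C. Aldol addition, retro-aldol cleavage and C3 epimerisation then equilibrate while the irreversible SNAr closure drains the aldolates. This should give 22 together with its 2,3-trans diastereomer F3, which has a (2R,3R)-configured lower ring, and the two are separated by chromatography. Catalyst control is replaced by thermodynamic control plus separation, and the two bonds are still formed in one flask.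

Step 8. n-BuLi may remove a benzylic OCH2 proton (followed by Wittig rearrangement) or the diarylmethine proton next to the ring (lateral metalation) instead of the ring C–H, so that the acyl group is misplaced or the ethers are scrambled. The fallback sets out from 3 and returns at 17, marking the position with bromine from the outset:
- Aryllithium 5 is quenched with 1,2-dibromotetrachloroethane to give 1,5-bis(benzyloxy)-2-bromo-3-fluorobenzene F4.
- LiN(i-Pr)2 at −78 °C removes the remaining C–H between F and OBn, and acrolein gives bromo allylic alcohol F5. The bromine has no ortho hydrogen, so neither aryne formation nor halogen migration can start.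
- Steps 3 and 4 are repeated unchanged to give bromo alkene F6 and bromo epoxide F7.
- The epoxide is opened with the Grignard reagent ArMgBr made from 10 and Mg, with CuI (copper iodide) as catalyst, so that the aryl bromide is not exchanged; this gives bromo alcohol F8.
- PMB protection as in step 6 gives bromo PMB ether F9.
- Bromine–lithium exchange of F9 with n-BuLi at −78 °C gives 17 without any deprotonation, and acylation with 16 gives 18.

Step 5. Epoxide 9, benzylic to a 2,4-dialkoxyaryl ring, may ionise during isolation or on contact with BF3 before the C–C bond forms, leading to Meinwald rearrangement and loss of stereochemical integrity. The fallback sets out from 7, 20 and aryllithium 5 and returns at 12, reversing the polarity so that the epoxide sits next to the less cation-stabilising 3,4,5-trialkoxyphenyl ring: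
- Arene 7 is lithiated (n-BuLi, TMEDA, THF) to [2,4,6-tris(benzyloxy)phenyl]lithium F10, which opens ethylene oxide to give 2-[2,4,6-tris(benzyloxy)phenyl]ethanol F11.
- An Appel reaction (CBr4, PPh3) gives bromide F12, and PPh3 gives phosphonium bromide F13.
- Wittig reaction of its ylide (NaN(SiMe3)2, THF, −78 °C) with 20 gives (Z)-alkene F14.
- Jacobsen epoxidation with the (R,R)-(salen)MnCl complex of trivalent manganese and NaOCl gives cis-epoxide F15 (2R,3S).
- Aryllithium 5 with BF3·OEt2 at −78 °C opens F15 at its benzylic carbon with inversion to give the same alcohol 12.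

Further compounds
F1 | step 10 | lithium (Z)-enolate of 18 | COc8ccc(CO[C@@H](Cc4c(OCc9ccccc9)cc(OCc9ccccc9)cc4OCc9ccccc9)[C@H](c5cc(OCc9ccccc9)c(OCc9ccccc9)c(OCc9ccccc9)c5)c1c(F)c(/C(O[Li])=C/OCc7ccc(OC)cc7)c(OCc9ccccc9)cc1OCc9ccccc9)cc8
F2 | step 10 | lithium aldolate of 18 and 20 | COc8ccc(CO[C@@H](Cc4c(OCc9ccccc9)cc(OCc9ccccc9)cc4OCc9ccccc9)[C@H](c5cc(OCc9ccccc9)c(OCc9ccccc9)c(OCc9ccccc9)c5)c1c(F)c(C(=O)[C@@H](OCc7ccc(OC)cc7)[C@@H](O[Li])c6cc(OCc9ccccc9)c(OCc9ccccc9)c(OCc9ccccc9)c6)c(OCc9ccccc9)cc1OCc9ccccc9)cc8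
F3 | step 10 | diastereomer of 22 with (2R,3R)-configured lower ring | COc8ccc(CO[C@@H](Cc4c(OCc9ccccc9)cc(OCc9ccccc9)cc4OCc9ccccc9)[C@H](c5cc(OCc9ccccc9)c(OCc9ccccc9)c(OCc9ccccc9)c5)c1c(OCc9ccccc9)cc(OCc9ccccc9)c2c1O[C@H](c6cc(OCc9ccccc9)c(OCc9ccccc9)c(OCc9ccccc9)c6)[C@@H](OCc7ccc(OC)cc7)C2=O)cc8
F4 | step 8 | 1,5-bis(benzyloxy)-2-bromo-3-fluorobenzene | Fc1cc(OCc9ccccc9)cc(OCc9ccccc9)c1Br
F5 | step 8 | 1-[4,6-bis(benzyloxy)-3-bromo-2-fluorophenyl]prop-2-en-1-ol (racemic) | OC(C=C)c1c(F)c(Br)c(OCc9ccccc9)cc1OCc9ccccc9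
F6 | step 8 | (E)-1-[4,6-bis(benzyloxy)-3-bromo-2-fluorophenyl]-3-[2,4,6-tris(benzyloxy)phenyl]prop-1-ene | Fc1c(Br)c(OCc9ccccc9)cc(OCc9ccccc9)c1/C=C/Cc4c(OCc9ccccc9)cc(OCc9ccccc9)cc4OCc9ccccc9
F7 | step 8 | (2S,3S)-2-[4,6-bis(benzyloxy)-3-bromo-2-fluorophenyl]-3-[2,4,6-tris(benzyloxy)benzyl]oxirane | Fc1c(Br)c(OCc9ccccc9)cc(OCc9ccccc9)c1[C@@H]2O[C@H]2Cc4c(OCc9ccccc9)cc(OCc9ccccc9)cc4OCc9ccccc9
F8 | step 8 | (1R,2S)-1-[4,6-bis(benzyloxy)-3-bromo-2-fluorophenyl]-1-[3,4,5-tris(benzyloxy)phenyl]-3-[2,4,6-tris(benzyloxy)phenyl]propan-2-ol | O[C@@H](Cc4c(OCc9ccccc9)cc(OCc9ccccc9)cc4OCc9ccccc9)[C@H](c5cc(OCc9ccccc9)c(OCc9ccccc9)c(OCc9ccccc9)c5)c1c(F)c(Br)c(OCc9ccccc9)cc1OCc9ccccc9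
F9 | step 8 | 4-methoxybenzyl ether of F8 | COc8ccc(CO[C@@H](Cc4c(OCc9ccccc9)cc(OCc9ccccc9)cc4OCc9ccccc9)[C@H](c5cc(OCc9ccccc9)c(OCc9ccccc9)c(OCc9ccccc9)c5)c1c(F)c(Br)c(OCc9ccccc9)cc1OCc9ccccc9)cc8
F10 | step 5 | [2,4,6-tris(benzyloxy)phenyl]lithium | [Li]c4c(OCc9ccccc9)cc(OCc9ccccc9)cc4OCc9ccccc9
F11 | step 5 | 2-[2,4,6-tris(benzyloxy)phenyl]ethanol | OCCc4c(OCc9ccccc9)cc(OCc9ccccc9)cc4OCc9ccccc9
F12 | step 5 | 1,3,5-tris(benzyloxy)-2-(2-bromoethyl)benzene | BrCCc4c(OCc9ccccc9)cc(OCc9ccccc9)cc4OCc9ccccc9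
F13 | step 5 | triphenyl{2-[2,4,6-tris(benzyloxy)phenyl]ethyl}phosphonium bromide | [Br-].c1ccccc1[P+](c1ccccc1)(c1ccccc1)CCc4c(OCc9ccccc9)cc(OCc9ccccc9)cc4OCc9ccccc9
F14 | step 5 | (Z)-1-[3,4,5-tris(benzyloxy)phenyl]-3-[2,4,6-tris(benzyloxy)phenyl]prop-1-ene | c5(/C=C\Cc4c(OCc9ccccc9)cc(OCc9ccccc9)cc4OCc9ccccc9)cc(OCc9ccccc9)c(OCc9ccccc9)c(OCc9ccccc9)c5
F15 | step 5 | (2R,3S)-2-[3,4,5-tris(benzyloxy)phenyl]-3-[2,4,6-tris(benzyloxy)benzyl]oxirane (cis) | c5([C@H]2O[C@H]2Cc4c(OCc9ccccc9)cc(OCc9ccccc9)cc4OCc9ccccc9)cc(OCc9ccccc9)c(OCc9ccccc9)c(OCc9ccccc9)c5
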